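## The problem

The target 23 is a (3R)-isoflavan: a chroman (rings A and C) that carries at C3 a 2,2-dimethyl-2H-chromene (rings B and D), bonded through chromene C8, which is C1' of ring B. Ring A has a single aromatic hydrogen (C8). Its methoxy group at C5 sits between the C4 methylene and the C6 prenyl group, and the C7 hydroxyl and O1 flank C8–H, so no substituent can be placed by the innate selectivity of a phloroglucinol ring. Ring B has its own positional demand: the pyran oxygen is ortho to the point of attachment and the free hydroxyl is para to it. C3 is the only stereocentre and lies between two methylene groups, so nothing in the molecule can relay configuration to it and it must come from a chiral catalyst. Once set it is safe only while no carbonyl group stands at C2 or C4. The ortho-prenylphenol cyclises in strong acid and is epoxidised by peracids, the chromene double bond is sensitive to acid, electrophiles and hydrogenation, and the free phenols are easily oxidised. Hydrogenolysis and boron trihalides are therefore excluded, and protecting groups must leave under mild acid or fluoride. The enabling feature is the C4–C3 unit: C4 is bonded to C4a of ring A, and C3 is bonded to C1' of ring B and to C2. This is the pattern a vinyl group acquires when one carbon takes an aryl nucleophile and the other an aryl electrophile. If the vinyl group sits on boron, the boron stays on C3 and can be exchanged stereospecifically for the C2 carbon, after which O1–C2 closes ring C.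

## Retrosynthesis

**23 to 21 (O–Si, then O1–C2).** The ring B silyl ether is cut first, back to 22, so that the last forward operation is a buffered fluoride treatment and not an acid step. Ring C is then opened at O1–C2 to give the phenolic primary alcohol 21. This bond is preferred over C4–C4a or C3–C4 because closure takes place at a primary carbon remote from the stereocentre. Only one hydroxyl of 21 is ortho to the side chain, so the Mitsunobu closure has no positional choice; keeping ring B silylated removes the third phenol from the reaction.

**21 to 18 (two acetals, C2–O and C2–C3).** Restoring the two MOM ethers gives 20. Its CH2OH group is traced to a CH2–B group in 19, and that to the secondary benzylic boronate 18 by removing one carbon. The C2 carbon is thus supplied by LiCH2Cl in a Matteson homologation. The alternative of carrying C2 on the vinyl partner would make a tertiary boronate and is rejected. The forward reaction must proceed with retention at C3 and stop after one insertion.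

**18 to 16, 15 and 9 (C3–C1' and C4–C4a).** Both aryl–carbon bonds of the two-carbon linker are cut in one operation. This leads to the ring B aryllithium 16, commercial vinylboronic acid pinacol ester 15 and the ring A triflate 9. The neighbouring options are a C3–C4 alkylation of a ring B arylacetic acid derivative, which needs stoichiometric chirality and leaves a carbonyl next to C3, and an isoflavene hydrogenation, which would not spare the chromene and prenyl double bonds. The chosen cut gives three fragments of comparable size, one of them bought. The forward reaction must bind one face of the vinyl ate complex 17 and accept a triflate flanked by two oxygen substituents.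

**9 to 7 (O–CH3, then C6–prenyl).** Demethylation gives phenol 8, and a retro-Claisen step moves the prenyl group back onto that oxygen as the 1,1-dimethylallyl ether 7. Direct C-prenylation of 1 would leave open which ortho hydroxyl is later methylated. In 7 one ortho carbon of the allyl ether carries the triflate, so the rearrangement can only reach the carbon that becomes C6, and the hydroxyl it releases is by construction the one to be methylated. Capping the other oxygen as the triflate beforehand prevents a catechol from forming.

**7 to 1 (S–O, aryl C–O, O–allyl, two acetals).** The triflate comes from phenol 6, and 6 from aldehyde 4 by Baeyer–Villiger oxidation through formate 5. Placing this oxidation before the Claisen step means the peracid meets only a deactivated vinyl group, not the trisubstituted prenyl alkene. Aldehyde 4 is the tertiary allyl ether of 2, made from carbonate 3, and 2 is the bis-MOM ether of symmetrical 2,4,6-trihydroxybenzaldehyde 1, whose chelated hydroxyl stays free.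

**16 to 10 (C–Li, ring D, O–propargyl, O–Si).** The aryllithium 16 comes from bromide 14 by halogen–lithium exchange. Ring D of 14 is opened by the reverse of a propargyl Claisen cascade to ether 13, made from phenol 11 and 3-chloro-3-methylbut-1-yne 12. Direct annulation of 4-bromoresorcinol 10 with an enal could use either hydroxyl and two ring carbons. In 13 the bromine blocks one ortho position, so only one chromene can form. Phenol 11 is the mono-silyl ether of 10; the bulky silyl group is chosen because it distinguishes the two hydroxyls on steric grounds and survives every step up to the last.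

## Roads not taken

**Alternative 1:** Ring A itself is cut, across C4a–C5 and C6–C7 with C7–C8 made in the closing step. The precursors are cyclobutenone A2, which already carries the C4–C3–C2 chain, ring B and the C3 configuration, and the alkynyl ether A3. On heating, A2 opens to a vinylketene, adds A3 in a [2+2] sense, opens again and closes by six-electron electrocyclisation; tautomerisation gives phenol A1 (Danheiser benzannulation).
- Merits: the mechanism places every ring A substituent. The methoxy group lands next to the chain, the prenyl group next to the new hydroxyl, and the C7 hydroxyl emerges free and distinct from the silylated C8a oxygen. On this point it is better than the chosen plan, which spends six steps on ring A.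
- Weak points: the key step sets no stereocentre, so A2 must first be made enantiopure by a separate asymmetric method. A2 is a vinylogous silyl ester and hydrolytically labile. A3 is a volatile, acid-sensitive methoxyalkyne with a skipped enyne. The route is linear, with all of ring B and the stereocentre invested before the riskiest step.
- Comparison: the chosen plan sets C3 catalytically in the step that joins the fragments and stays convergent. Against the regiochemical economy of A1 it has to set a ring A synthesis controlled by rearrangement (steps 1 to 6) and a hindered triflate.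

**Alternative 2:** The cuts are C3–C4 and O1–C2 at the lactone oxidation level, leading to the symmetrical sulfone A5 and the ring B arylacetic acid A6. Base expels sulfinate from A5 to give an ortho-quinone methide. A chiral isothiourea, acylated by activated A6, forms a C1-ammonium enolate that adds to the quinone methide and lactonises to dihydrocoumarin A4.
- Merits: the step is catalytic, enantioselective and metal-free, and it closes ring C while setting C3. The chosen key step closes no ring, so this one does more.
- Weak points: C3–H of A4 is alpha to the lactone carbonyl and benzylic, so it is open to epimerisation under the base needed afterwards. The lactone must be reduced and ring C closed a second time. A4 lacks the O-methyl and the C6 prenyl group, and late C-prenylation would have to distinguish C6 from C8, both lying between two oxygens. Installing these groups in A5 removes its symmetry and crowds the quinone methide.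
- Comparison: the chosen plan brings in ring A fully substituted and never places a carbonyl next to C3. It pays with three further operations to reach ring C, an organolithium and a palladium catalyst.

**Alternative 3:** Ring D is cut at the aryl C3'–CH bond and the O–CMe2 bond, giving the 2'-O-(1,1-dimethylpropargyl) isoflavan A8. Heating triggers Claisen rearrangement, [1,5]-hydrogen shift and oxa-6π closure to A7, whose acetals are then removed.
- Merits: the cascade is reliable and has only one free ortho carbon. The chromene appears at the very end and never meets organolithium, palladium or peroxide. In this respect it is safer than the chosen plan, which carries the chromene through five steps.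
- Weak points: it leaves the stereocentre and the union of rings A and B to some other method. It needs the 2'-oxygen differentiated from the 4'-oxygen and from both ring A oxygens, so an extra orthogonal protecting group and a late propargylation of a hindered hydroxyl. The full-size intermediate is heated to about 150 °C or more.
- Comparison: the chosen plan uses the same cascade on the small ether 13 (step 9), with bromine as the blocking group. It gives up the safety of a late chromene and gains fewer protecting-group steps. Should the chromene prove incompatible with the key step, this alternative combined with the same conjunctive coupling would be the natural repair.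

Key step: step 10

Assumptions:
- The sense of induction of the MandyPhos ligand is not predicted here; the antipode that gives the (R)-boronate 18 is used, both antipodes being available.
- Carbonate 3 is taken as a catalogue reagent; otherwise it is made in one operation from 2-methylbut-3-en-2-ol and di-tert-butyl dicarbonate.

## Route

Step 1
Reactants: 1 2,4,6-trihydroxybenzaldehyde
Product: 2 2-hydroxy-4,6-bis(methoxymethoxy)benzaldehyde
Conditions: MOMCl (2.1 equiv), i-Pr2NEt, CH2Cl2, 0 °C → rt
Reagents that add atoms: chloromethyl methyl ether, COCCl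
Why: Selective acetal (MOM) protection of a polyphenol aldehyde; the para hydroxyl and one of the two equivalent ortho hydroxyls react, while the remaining ortho hydroxyl is held in a hydrogen bond to the formyl group and stays free, and the symmetry of 1 allows only one bis-ether.

Step 2
Reactants: 2 2-hydroxy-4,6-bis(methoxymethoxy)benzaldehyde; 3 tert-butyl 2-methylbut-3-en-2-yl carbonate
Product: 4 2,4-bis(methoxymethoxy)-6-[(2-methylbut-3-en-2-yl)oxy]benzaldehyde
Conditions: Pd(PPh3)4 (3 mol%), THF, 0 °C → rt
Reagents that add atoms: none
Why: Tsuji–Trost O-allylation; the phenoxide attacks the 1,1-dimethylallyl palladium cation at its more substituted terminus under kinetic control to give the tertiary aryl ether, the tert-butoxide released on decarboxylation acting as base, and low temperature with a short reaction time keeps the branched ether from re-ionising to the linear prenyl ether.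

Step 3
Reactants: 4 2,4-bis(methoxymethoxy)-6-[(2-methylbut-3-en-2-yl)oxy]benzaldehyde
Product: 6 2,4-bis(methoxymethoxy)-6-[(2-methylbut-3-en-2-yl)oxy]phenol, via aryl formate 5 (not isolated)
Conditions: mCPBA (1.1 equiv), NaHCO3, CH2Cl2, 0 °C; then K2CO3 (cat.), MeOH, 0 °C
Reagents that add atoms: 3-chloroperoxybenzoic acid, OOC(=O)c1cccc(Cl)c1
Why: Baeyer–Villiger (Dakin-type) oxidation; the trioxygenated aryl group migrates in preference to hydrogen, and the aldehyde reacts much faster with the peracid than the monosubstituted vinyl group, which carries an allylic aryloxy group, while the buffer protects the tertiary allyl ether and the acetals and mild methanolysis cleaves the formate.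

Step 4
Reactants: 6 2,4-bis(methoxymethoxy)-6-[(2-methylbut-3-en-2-yl)oxy]phenol
Product: 7 2,4-bis(methoxymethoxy)-6-[(2-methylbut-3-en-2-yl)oxy]phenyl trifluoromethanesulfonate
Conditions: PhNTf2, Et3N, DMAP (cat.), CH2Cl2, 0 °C → rt
Reagents that add atoms: N-phenylbis(trifluoromethanesulfonimide), O=S(=O)(N(c1ccccc1)S(=O)(=O)C(F)(F)F)C(F)(F)F
Why: O-Sulfonylation of a hindered phenol with a mild triflyl donor under amine base, which leaves the acid-labile tertiary allyl ether and the acetals untouched and caps the oxygen that would otherwise form a catechol with the hydroxyl released in step 5.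

Step 5
Reactants: 7 2,4-bis(methoxymethoxy)-6-[(2-methylbut-3-en-2-yl)oxy]phenyl trifluoromethanesulfonate
Product: 8 2-hydroxy-4,6-bis(methoxymethoxy)-3-(3-methylbut-2-en-1-yl)phenyl trifluoromethanesulfonate
Conditions: N,N-diethylaniline, 130 °C
Reagents that add atoms: none
Why: Aromatic Claisen rearrangement of an aryl 1,1-dimethylallyl ether; one ortho carbon bears the triflate, so the allyl terminus can only be delivered to the other, where tautomerisation gives the ortho-prenylphenol, and the amine solvent suppresses acid-catalysed ionisation of the ether.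

Step 6
Reactants: 8 2-hydroxy-4,6-bis(methoxymethoxy)-3-(3-methylbut-2-en-1-yl)phenyl trifluoromethanesulfonate
Product: 9 2-methoxy-4,6-bis(methoxymethoxy)-3-(3-methylbut-2-en-1-yl)phenyl trifluoromethanesulfonate
Conditions: MeI, K2CO3, acetone, rt
Reagents that add atoms: iodomethane, CI
Why: Williamson O-methylation of the only free phenol; transfer of the triflyl group to the neighbouring phenoxide would need an endocyclic five-membered transition state at sulfur that cannot reach an in-line geometry, so the triflate should stay in place at room temperature.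

Step 7
Reactants: 10 4-bromoresorcinol
Product: 11 2-bromo-5-[(triisopropylsilyl)oxy]phenol
Conditions: TIPSCl (1.0 equiv), imidazole, CH2Cl2, −20 → 0 °C
Reagents that add atoms: chlorotri(propan-2-yl)silane, CC(C)[Si](Cl)(C(C)C)C(C)C
Why: Site-selective silylation with a bulky silyl chloride; the hydroxyl ortho to bromine is shielded and engaged in an O–H···Br contact, whereas the hydroxyl para to bromine is flanked by two hydrogens and should react first.

Step 8
Reactants: 11 2-bromo-5-[(triisopropylsilyl)oxy]phenol; 12 3-chloro-3-methylbut-1-yne
Product: 13 {4-bromo-3-[(2-methylbut-3-yn-2-yl)oxy]phenoxy}tri(propan-2-yl)silane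
Conditions: DBU, CuCl2·2H2O (1 mol%), MeCN, 0 °C
Reagents that add atoms: none
Why: Copper-catalysed propargylic etherification of a phenol with a tertiary propargyl chloride, the standard entry to aryl 1,1-dimethylpropargyl ethers; the aryl silyl ether tolerates DBU in dry acetonitrile at 0 °C.

Step 9
Reactants: 13 {4-bromo-3-[(2-methylbut-3-yn-2-yl)oxy]phenoxy}tri(propan-2-yl)silane
Product: 14 [(8-bromo-2,2-dimethyl-2H-chromen-5-yl)oxy]tri(propan-2-yl)silane
Conditions: N,N-diethylaniline, 170 °C
Reagents that add atoms: none
Why: Propargyl Claisen rearrangement followed by [1,5]-hydrogen shift and oxa-6π electrocyclisation; bromine occupies one ortho position, so ring D can only fuse at the carbon between the two oxygens and a single chromene regioisomer is possible.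

Step 10
Reactants: 14 [(8-bromo-2,2-dimethyl-2H-chromen-5-yl)oxy]tri(propan-2-yl)silane; 15 vinylboronic acid pinacol ester; 9 2-methoxy-4,6-bis(methoxymethoxy)-3-(3-methylbut-2-en-1-yl)phenyl trifluoromethanesulfonate
Product: 18 2-[(1R)-1-{2,2-dimethyl-5-[(triisopropylsilyl)oxy]-2H-chromen-8-yl}-2-[2-methoxy-4,6-bis(methoxymethoxy)-3-(3-methylbut-2-en-1-yl)phenyl]ethyl]-4,4,5,5-tetramethyl-1,3,2-dioxaborolane, via ring B aryllithium 16 (not isolated), via lithium vinylboron ate complex 17 (not isolated)
Conditions: t-BuLi (2 equiv), Et2O, −78 °C; 15, −78 °C → rt; evaporate; 9, Pd(OAc)2 (2 mol%), MandyPhos ligand [1,1'-bis{bis(4-methoxy-3,5-dimethylphenyl)phosphino}-2,2'-bis{α-(dimethylamino)benzyl}ferrocene] (2.4 mol%), KOSO2CF3 (2 equiv), THF, 60 °C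
Reagents that add atoms: none
Why: Bromine–lithium exchange gives aryllithium 16, which adds to the boron of 15 to form the ate complex 17. Oxidative addition of triflate 9 to zerovalent palladium gives a cationic arylpalladium complex (divalent palladium) that binds the vinyl group of 17; this induces an anti 1,2-shift of the ring B aryl group from boron to the α-carbon as palladium bonds to the β-carbon, and reductive elimination then forms C4–C4a and returns zerovalent palladium. The closest known reaction type is the palladium-catalysed enantioselective conjunctive cross-coupling of vinylboron ate complexes with aryl triflates. No ring is closed. C3 is created in the metallate shift, and its configuration is decided by which face of the vinyl group the chiral bisphosphine–palladium centre binds, that is by the ligand alone. The step must prefer this path over direct transfer of aryl or vinyl from boron to palladium and over Heck reaction at the prenyl or chromene double bonds: the triflate counter-ion, with KOSO2CF3 to take up the bromide from the exchange, keeps palladium cationic and olefin-binding, and the electron-rich vinyl ate complex binds far better than a trisubstituted or cis-disubstituted alkene. The electron-rich ortho-alkoxyaryl group migrates readily, whereas the pinacol oxygens do not.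

Step 11
Reactants: 18 2-[(1R)-1-{2,2-dimethyl-5-[(triisopropylsilyl)oxy]-2H-chromen-8-yl}-2-[2-methoxy-4,6-bis(methoxymethoxy)-3-(3-methylbut-2-en-1-yl)phenyl]ethyl]-4,4,5,5-tetramethyl-1,3,2-dioxaborolane
Product: 20 (2R)-2-{2,2-dimethyl-5-[(triisopropylsilyl)oxy]-2H-chromen-8-yl}-3-[2-methoxy-4,6-bis(methoxymethoxy)-3-(3-methylbut-2-en-1-yl)phenyl]propan-1-ol, via homologated pinacol boronate 19 (not isolated)
Conditions: ICH2Cl, n-BuLi, THF, −78 °C → rt; then H2O2, NaOH (aq), 0 °C
Reagents that add atoms: chloroiodomethane, ClCI; hydrogen peroxide, OO
Why: Matteson homologation; LiCH2Cl generated in the presence of 18 is captured on boron at −78 °C and on warming the secondary benzylic carbon migrates to the CH2 group with loss of chloride and retention at C3, excess carbenoid decomposing before it can add to the product, and alkaline peroxide then oxidises the primary C–B bond.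

Step 12
Reactants: 20 (2R)-2-{2,2-dimethyl-5-[(triisopropylsilyl)oxy]-2H-chromen-8-yl}-3-[2-methoxy-4,6-bis(methoxymethoxy)-3-(3-methylbut-2-en-1-yl)phenyl]propan-1-ol
Product: 21 4-[(2R)-2-{2,2-dimethyl-5-[(triisopropylsilyl)oxy]-2H-chromen-8-yl}-3-hydroxypropyl]-5-methoxy-6-(3-methylbut-2-en-1-yl)benzene-1,3-diol
Conditions: HCl (1 M in MeOH), 0 °C → rt
Reagents that add atoms: none
Why: Acid-catalysed methanolysis (transacetalisation) of the two aryl MOM ethers with formaldehyde trapped as dimethoxymethane, a deprotection with ample precedent on prenylated polyphenols; the aryl silyl ether, the chromene and the prenyl alkene should tolerate dilute methanolic acid at or below room temperature for the time needed.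

Step 13
Reactants: 21 4-[(2R)-2-{2,2-dimethyl-5-[(triisopropylsilyl)oxy]-2H-chromen-8-yl}-3-hydroxypropyl]-5-methoxy-6-(3-methylbut-2-en-1-yl)benzene-1,3-diol
Product: 22 (3R)-3-{2,2-dimethyl-5-[(triisopropylsilyl)oxy]-2H-chromen-8-yl}-5-methoxy-6-(3-methylbut-2-en-1-yl)-3,4-dihydro-2H-chromen-7-ol
Conditions: PPh3, DIAD, THF (0.01 M), 0 °C → rt
Reagents that add atoms: none
Why: Intramolecular Mitsunobu etherification (6-exo-tet); only the hydroxyl ortho to the side chain can reach the activated primary carbon, the other ring A phenol would have to bridge meta and the ring B phenol is still silylated, and since substitution occurs at primary C2 the stereocentre C3 is untouched.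

Step 14
Reactants: 22 (3R)-3-{2,2-dimethyl-5-[(triisopropylsilyl)oxy]-2H-chromen-8-yl}-5-methoxy-6-(3-methylbut-2-en-1-yl)-3,4-dihydro-2H-chromen-7-ol
Product: 23 (3R)-3-(5-hydroxy-2,2-dimethyl-2H-chromen-8-yl)-5-methoxy-6-(3-methylbut-2-en-1-yl)-3,4-dihydro-2H-chromen-7-ol
Conditions: n-Bu4NF, AcOH, THF, 0 °C
Reagents that add atoms: none
Why: Fluoride-induced cleavage of an aryl silyl ether; acetic acid buffers the phenoxide, so the electron-rich product meets neither base nor mineral acid in the last step.

## Compound list

1 | 2,4,6-trihydroxybenzaldehyde | O=Cc1c(O)cc(O)cc1O | starting material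
2 | 2-hydroxy-4,6-bis(methoxymethoxy)benzaldehyde | O=Cc1c(O)cc(OCOC)cc1OCOC | intermediate
3 | tert-butyl 2-methylbut-3-en-2-yl carbonate | C=CC(C)(C)OC(=O)OC(C)(C)C | starting material
4 | 2,4-bis(methoxymethoxy)-6-[(2-methylbut-3-en-2-yl)oxy]benzaldehyde | O=Cc1c(OC(C)(C)C=C)cc(OCOC)cc1OCOC | intermediate
5 | 2,4-bis(methoxymethoxy)-6-[(2-methylbut-3-en-2-yl)oxy]phenyl formate | O=COc1c(OC(C)(C)C=C)cc(OCOC)cc1OCOC | intermediate
6 | 2,4-bis(methoxymethoxy)-6-[(2-methylbut-3-en-2-yl)oxy]phenol | Oc1c(OC(C)(C)C=C)cc(OCOC)cc1OCOC | intermediate
7 | 2,4-bis(methoxymethoxy)-6-[(2-methylbut-3-en-2-yl)oxy]phenyl trifluoromethanesulfonate | C=CC(C)(C)Oc1cc(OCOC)cc(OCOC)c1OS(=O)(=O)C(F)(F)F | intermediate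
8 | 2-hydroxy-4,6-bis(methoxymethoxy)-3-(3-methylbut-2-en-1-yl)phenyl trifluoromethanesulfonate | Oc1c(CC=C(C)C)c(OCOC)cc(OCOC)c1OS(=O)(=O)C(F)(F)F | intermediate
9 | 2-methoxy-4,6-bis(methoxymethoxy)-3-(3-methylbut-2-en-1-yl)phenyl trifluoromethanesulfonate | COc1c(CC=C(C)C)c(OCOC)cc(OCOC)c1OS(=O)(=O)C(F)(F)F | intermediate
10 | 4-bromoresorcinol | Oc1ccc(Br)c(O)c1 | starting material
11 | 2-bromo-5-[(triisopropylsilyl)oxy]phenol | Oc1cc(O[Si](C(C)C)(C(C)C)C(C)C)ccc1Br | intermediate
12 | 3-chloro-3-methylbut-1-yne | C#CC(C)(C)Cl | starting material
13 | {4-bromo-3-[(2-methylbut-3-yn-2-yl)oxy]phenoxy}tri(propan-2-yl)silane | C#CC(C)(C)Oc1cc(O[Si](C(C)C)(C(C)C)C(C)C)ccc1Br | intermediate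
14 | [(8-bromo-2,2-dimethyl-2H-chromen-5-yl)oxy]tri(propan-2-yl)silane | Brc1ccc(O[Si](C(C)C)(C(C)C)C(C)C)c2c1OC(C)(C)C=C2 | intermediate
15 | vinylboronic acid pinacol ester | C=CB1OC(C)(C)C(C)(C)O1 | starting material
16 | {2,2-dimethyl-5-[(triisopropylsilyl)oxy]-2H-chromen-8-yl}lithium | [Li]c1ccc(O[Si](C(C)C)(C(C)C)C(C)C)c2c1OC(C)(C)C=C2 | intermediate
17 | lithium {2,2-dimethyl-5-[(triisopropylsilyl)oxy]-2H-chromen-8-yl}(ethenyl)(pinacolato)borate | [Li+].C=C[B-]1(c2ccc(O[Si](C(C)C)(C(C)C)C(C)C)c3c2OC(C)(C)C=C3)OC(C)(C)C(C)(C)O1 | intermediate
18 | 2-[(1R)-1-{2,2-dimethyl-5-[(triisopropylsilyl)oxy]-2H-chromen-8-yl}-2-[2-methoxy-4,6-bis(methoxymethoxy)-3-(3-methylbut-2-en-1-yl)phenyl]ethyl]-4,4,5,5-tetramethyl-1,3,2-dioxaborolane | COc1c(CC=C(C)C)c(OCOC)cc(OCOC)c1C[C@H](c1ccc(O[Si](C(C)C)(C(C)C)C(C)C)c2c1OC(C)(C)C=C2)B1OC(C)(C)C(C)(C)O1 | intermediate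
19 | 2-[(2R)-2-{2,2-dimethyl-5-[(triisopropylsilyl)oxy]-2H-chromen-8-yl}-3-[2-methoxy-4,6-bis(methoxymethoxy)-3-(3-methylbut-2-en-1-yl)phenyl]propyl]-4,4,5,5-tetramethyl-1,3,2-dioxaborolane | COc1c(CC=C(C)C)c(OCOC)cc(OCOC)c1C[C@H](c1ccc(O[Si](C(C)C)(C(C)C)C(C)C)c2c1OC(C)(C)C=C2)CB1OC(C)(C)C(C)(C)O1 | intermediate
20 | (2R)-2-{2,2-dimethyl-5-[(triisopropylsilyl)oxy]-2H-chromen-8-yl}-3-[2-methoxy-4,6-bis(methoxymethoxy)-3-(3-methylbut-2-en-1-yl)phenyl]propan-1-ol | COc1c(CC=C(C)C)c(OCOC)cc(OCOC)c1C[C@H](c1ccc(O[Si](C(C)C)(C(C)C)C(C)C)c2c1OC(C)(C)C=C2)CO | intermediate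
21 | 4-[(2R)-2-{2,2-dimethyl-5-[(triisopropylsilyl)oxy]-2H-chromen-8-yl}-3-hydroxypropyl]-5-methoxy-6-(3-methylbut-2-en-1-yl)benzene-1,3-diol | COc1c(CC=C(C)C)c(O)cc(O)c1C[C@H](c1ccc(O[Si](C(C)C)(C(C)C)C(C)C)c2c1OC(C)(C)C=C2)CO | intermediate
22 | (3R)-3-{2,2-dimethyl-5-[(triisopropylsilyl)oxy]-2H-chromen-8-yl}-5-methoxy-6-(3-methylbut-2-en-1-yl)-3,4-dihydro-2H-chromen-7-ol | COc1c(CC=C(C)C)c(O)cc2c1C[C@H](c1ccc(O[Si](C(C)C)(C(C)C)C(C)C)c3c1OC(C)(C)C=C3)CO2 | intermediate
23 | (3R)-3-(5-hydroxy-2,2-dimethyl-2H-chromen-8-yl)-5-methoxy-6-(3-methylbut-2-en-1-yl)-3,4-dihydro-2H-chromen-7-ol | COc1c(CC=C(C)C)c(O)cc2c1C[C@H](c1ccc(O)c3c1OC(C)(C)C=C3)CO2 | target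

## Step count and risks

Total step count: 14. Longest linear sequence: 11 steps (steps 1 to 6, then 10 to 14); the ring B branch (steps 7 to 9) joins at step 10.

**Step 10 (key step).** Oxidative addition of the electron-rich triflate 9, flanked by two oxygen substituents, may be slow. The ate complex 17 could then pass its aryl or vinyl group directly to palladium or undergo protodeboronation, and the crowded partners could erode facial selectivity. Fallback: bromide 14 is vinylated with 15 by Suzuki coupling (PdCl2(dppf), K2CO3, dioxane/water) to 8-ethenyl-2,2-dimethyl-5-[(triisopropylsilyl)oxy]-2H-chromene F1. F1 undergoes platinum-catalysed enantioselective diboration (Pt(dba)3, TADDOL-derived phosphonite, B2pin2) to the (R)-1,2-bis(boronate) F2. The primary C–B bond of F2 is then coupled selectively with 9 (Pd(OAc)2, RuPhos, KOH, THF/water), which returns to the route at 18.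

**Step 2.** The branched ether could re-ionise on palladium and collect as the linear O-prenyl ether, which would rearrange to the wrong allyl isomer in step 5. Fallback: 2 is etherified with 12 under copper catalysis (DBU, CuCl2, MeCN) to 2,4-bis(methoxymethoxy)-6-[(2-methylbut-3-yn-2-yl)oxy]benzaldehyde F3. Semi-hydrogenation of F3 (H2, Pd/CaCO3 poisoned with Pb(OAc)2, quinoline) returns to the route at 4.

**Step 3.** The peracid could epoxidise the vinyl group, the tertiary allyl ether could ionise in the acidic medium, or the electron-rich phenol could be over-oxidised. Fallback: the oxidation is carried out on the alkyne, which is inert to peracid and more robust to acid. Starting from 2, the propargyl ether F3 (made as above) is oxidised with mCPBA to the formate F4 and methanolysed to 2,4-bis(methoxymethoxy)-6-[(2-methylbut-3-yn-2-yl)oxy]phenol F5. F5 is converted with PhNTf2 into the triflate F6, and semi-hydrogenation of F6 returns to the route at 7.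

**Step 7.** Site selectivity between the two hydroxyls of 10 may be insufficient, or bis-silylation may intervene. Fallback: the order is reversed and the choice is made by acidity. With one equivalent of DBU the more acidic hydroxyl ortho to bromine is the main phenoxide, and copper-catalysed propargylation of 10 with 12 gives 4-bromo-3-[(2-methylbut-3-yn-2-yl)oxy]phenol F7. Silylation of the remaining hydroxyl of F7 with TIPSCl returns to the route at 13.

**Step 12.** Brønsted acid may cyclise the prenyl group onto the newly freed C7 hydroxyl or add methanol across the chromene or prenyl double bond, and released formaldehyde may attack the electron-rich ring A. Fallback: the acetals of 20 are exchanged under non-protic conditions (TMSOTf, 2,2'-bipyridyl, MeCN, 0 °C) to give the tris(trimethylsilyl) ether F8. F8 is hydrolysed with citric acid in methanol at 0 °C, which returns to the route at 21.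

## Further compounds

F1 | step 10 | 8-ethenyl-2,2-dimethyl-5-[(triisopropylsilyl)oxy]-2H-chromene | C=Cc1ccc(O[Si](C(C)C)(C(C)C)C(C)C)c2c1OC(C)(C)C=C2
F2 | step 10 | 2,2'-[(1R)-1-{2,2-dimethyl-5-[(triisopropylsilyl)oxy]-2H-chromen-8-yl}ethane-1,2-diyl]bis(4,4,5,5-tetramethyl-1,3,2-dioxaborolane) | CC1(C)OB(C[C@H](c2ccc(O[Si](C(C)C)(C(C)C)C(C)C)c3c2OC(C)(C)C=C3)B2OC(C)(C)C(C)(C)O2)OC1(C)C
F3 | step 2 | 2,4-bis(methoxymethoxy)-6-[(2-methylbut-3-yn-2-yl)oxy]benzaldehyde | O=Cc1c(OC(C)(C)C#C)cc(OCOC)cc1OCOC
F4 | step 3 | 2,4-bis(methoxymethoxy)-6-[(2-methylbut-3-yn-2-yl)oxy]phenyl formate | O=COc1c(OC(C)(C)C#C)cc(OCOC)cc1OCOC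
F5 | step 3 | 2,4-bis(methoxymethoxy)-6-[(2-methylbut-3-yn-2-yl)oxy]phenol | Oc1c(OC(C)(C)C#C)cc(OCOC)cc1OCOC
F6 | step 3 | 2,4-bis(methoxymethoxy)-6-[(2-methylbut-3-yn-2-yl)oxy]phenyl trifluoromethanesulfonate | C#CC(C)(C)Oc1cc(OCOC)cc(OCOC)c1OS(=O)(=O)C(F)(F)F
F7 | step 7 | 4-bromo-3-[(2-methylbut-3-yn-2-yl)oxy]phenol | C#CC(C)(C)Oc1cc(O)ccc1Br
F8 | step 12 | {[(2R)-2-{2,2-dimethyl-5-[(triisopropylsilyl)oxy]-2H-chromen-8-yl}-3-[2-methoxy-3-(3-methylbut-2-en-1-yl)-4,6-bis(trimethylsilyloxy)phenyl]propyl]oxy}trimethylsilane | COc1c(CC=C(C)C)c(O[Si](C)(C)C)cc(O[Si](C)(C)C)c1C[C@H](c1ccc(O[Si](C(C)C)(C(C)C)C(C)C)c2c1OC(C)(C)C=C2)CO[Si](C)(C)C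
A1 | alternative 1 | 4-[(2R)-3-[(tert-butyldimethylsilyl)oxy]-2-[5-(methoxymethoxy)-2,2-dimethyl-2H-chromen-8-yl]propyl]-3-methoxy-2-(3-methylbut-2-en-1-yl)-5-[(triisopropylsilyl)oxy]phenol | COc1c(CC=C(C)C)c(O)cc(O[Si](C(C)C)(C(C)C)C(C)C)c1C[C@H](c1ccc(OCOC)c2c1OC(C)(C)C=C2)CO[Si](C)(C)C(C)(C)C
A2 | alternative 1 | 2-[(2R)-3-[(tert-butyldimethylsilyl)oxy]-2-[5-(methoxymethoxy)-2,2-dimethyl-2H-chromen-8-yl]propyl]-3-[(triisopropylsilyl)oxy]cyclobut-2-en-1-one | O=C1CC(O[Si](C(C)C)(C(C)C)C(C)C)=C1C[C@H](c1ccc(OCOC)c2c1OC(C)(C)C=C2)CO[Si](C)(C)C(C)(C)C
A3 | alternative 1 | 1-methoxy-5-methylhex-4-en-1-yne | COC#CCC=C(C)C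
A4 | alternative 2 | (3R)-5-hydroxy-7-(methoxymethoxy)-3-[5-(methoxymethoxy)-2,2-dimethyl-2H-chromen-8-yl]chroman-2-one | COCOc1cc(O)c2C[C@H](c3ccc(OCOC)c4c3OC(C)(C)C=C4)C(=O)Oc2c1
A5 | alternative 2 | 5-(methoxymethoxy)-2-[(4-methylbenzenesulfonyl)methyl]benzene-1,3-diol | COCOc1cc(O)c(CS(=O)(=O)c2ccc(C)cc2)c(O)c1
A6 | alternative 2 | [5-(methoxymethoxy)-2,2-dimethyl-2H-chromen-8-yl]acetic acid | OC(=O)Cc1ccc(OCOC)c2c1OC(C)(C)C=C2
A7 | alternative 3 | (3R)-5-methoxy-7-(methoxymethoxy)-3-[5-(methoxymethoxy)-2,2-dimethyl-2H-chromen-8-yl]-6-(3-methylbut-2-en-1-yl)-3,4-dihydro-2H-chromene | COc1c(CC=C(C)C)c(OCOC)cc2c1C[C@H](c1ccc(OCOC)c3c1OC(C)(C)C=C3)CO2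
A8 | alternative 3 | (3R)-5-methoxy-7-(methoxymethoxy)-3-{4-(methoxymethoxy)-2-[(2-methylbut-3-yn-2-yl)oxy]phenyl}-6-(3-methylbut-2-en-1-yl)-3,4-dihydro-2H-chromene | COc1c(CC=C(C)C)c(OCOC)cc2c1C[C@H](c1ccc(OCOC)cc1OC(C)(C)C#C)CO2
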